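The route rests on cutting the tetrasubstituted C14=C15 bond that the butenolide (C14, C15, C16, O, C18) shares with the cyclohexene (C8–C11, C14, C15), together with the lactone C16–O bond. One condensation cascade forms both from the open-chain 1,5-diketone 15: its β-keto ester (C8, C15, C16) attacks the hydroxymethyl ketone (C14, C18), and the C18 hydroxyl then lactonises. Compound 15 already carries C10 and C11, set by alkylating a δ-lactone, and bears a vinyl group at C11 instead of a protected hydroxyethyl arm, so that C13 is borylated directly. Suzuki coupling and an epoxide-opening etherification then close the twelve-membered ether bridge.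

Key step: step 9

Remark: core atoms are numbered C8–C16 and C18 as in the natural product, the ether bridge C1′ (methyl-bearing alkene carbon) to C6′ (CH2OH); methyl hydrogen (R)-3-methylglutarate is assumed to be a catalogue compound of high enantiomeric purity.

Step 1
Reactants: 1 methyl hydrogen (R)-3-methylglutarate
Product: 3 (4R)-4-methyltetrahydro-2H-pyran-2-one, via hydroxy ester 2 (not isolated)
Conditions: BH3·SMe2, THF, 0 °C to rt; MeOH; then TsOH·H2O (cat.), toluene, 60 °C
Reagents that add atoms: none
Why: Chemoselective borane reduction takes the free acid much faster than the methyl ester, and the δ-hydroxy ester then lactonises under acid catalysis; the C10 stereocentre comes from 1 and is not touched.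

Step 2
Reactants: 3 (4R)-4-methyltetrahydro-2H-pyran-2-one
Product: 4 (3S,4R)-3,4-dimethyltetrahydro-2H-pyran-2-one
Conditions: LiN(iPr)2, THF, −78 °C; MeI, −78 to −40 °C
Reagents that add atoms: iodomethane, CI
Why: Enolate alkylation of the δ-lactone should place the methyl group mainly anti to the C10 methyl, and the configuration made here at C11 is of no consequence because this carbon is enolised again in step 3.

Step 3
Reactants: 4 (3S,4R)-3,4-dimethyltetrahydro-2H-pyran-2-one; 5 phenyl vinyl sulfoxide
Product: 6 (3S,4R)-3,4-dimethyl-3-[2-(phenylsulfinyl)ethyl]tetrahydro-2H-pyran-2-one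
Conditions: LiN(iPr)2, THF, −78 °C; then 5, −78 to −20 °C; aq. NH4Cl
Reagents that add atoms: none
Why: Michael addition of the tetrasubstituted lithium enolate to the vinyl sulfoxide (a vinyl cation equivalent); allylic 1,2-strain with the C11 methyl holds the C10 methyl pseudoaxial on the enolate, so the acceptor is attacked on the opposite face, the new arm ends up trans to the C10 methyl and C11 is set as S.

Step 4
Reactants: 6 (3S,4R)-3,4-dimethyl-3-[2-(phenylsulfinyl)ethyl]tetrahydro-2H-pyran-2-one
Product: 7 (3S,4R)-3,4-dimethyl-3-vinyltetrahydro-2H-pyran-2-one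
Conditions: NaHCO3, toluene, 110 °C
Reagents that add atoms: none
Why: Sulfoxide pyrolysis (thermal syn-elimination) can take a hydrogen only from C12, so the C12=C13 vinyl group should form without touching either stereocentre.

Step 5
Reactants: 7 (3S,4R)-3,4-dimethyl-3-vinyltetrahydro-2H-pyran-2-one; 8 tributyl[(methoxymethoxy)methyl]stannane
Product: 10 (3S,4R)-6-hydroxy-1-(methoxymethoxy)-3,4-dimethyl-3-vinylhexan-2-one, via organolithium 9 (not isolated)
Conditions: 8, n-BuLi, THF, −78 °C; then 7, −78 °C; aq. NH4Cl
Reagents that add atoms: none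
Why: Tin–lithium exchange gives the α-alkoxymethyllithium, which adds only once to the lactone carbonyl (nucleophilic acyl addition) because the lithium hemiketal alkoxide persists at −78 °C and opens to the hydroxy ketone, in equilibrium with its cyclic hemiketal, on work-up.

Step 6
Reactants: 10 (3S,4R)-6-hydroxy-1-(methoxymethoxy)-3,4-dimethyl-3-vinylhexan-2-one
Product: 11 (3R,4S)-6-(methoxymethoxy)-3,4-dimethyl-5-oxo-4-vinylhexanoic acid
Conditions: 2,2,6,6-tetramethylpiperidin-1-oxyl (cat.), PhI(OAc)2, MeCN/H2O, rt
Reagents that add atoms: water, O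
Why: Oxoammonium-mediated oxidation takes the primary C8 alcohol through the aldehyde hydrate to the acid and should leave the ketone, the vinyl group and the acetal alone, while the non-oxidisable hemiketal form of 10 drains through the open chain.

Step 7
Reactants: 11 (3R,4S)-6-(methoxymethoxy)-3,4-dimethyl-5-oxo-4-vinylhexanoic acid; 12 potassium methyl malonate
Product: 14 methyl (5R,6S)-8-(methoxymethoxy)-5,6-dimethyl-3,7-dioxo-6-vinyloctanoate, via acyl imidazolide 13 (not isolated)
Conditions: 1,1′-carbonyldiimidazole, THF, rt; then 12, MgCl2, Et3N, MeCN, rt to 45 °C; 1 M HCl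
Reagents that add atoms: none
Why: Masamune–Brooks homologation, in which the acyl imidazolide is C-acylated by the magnesium enolate of the malonate half-ester and the adduct loses CO2 on acidification, builds the C8/C15/C16 β-keto ester without a base strong enough to cleave the C10–C11 bond.

Step 8
Reactants: 14 methyl (5R,6S)-8-(methoxymethoxy)-5,6-dimethyl-3,7-dioxo-6-vinyloctanoate
Product: 15 methyl (5R,6S)-8-hydroxy-5,6-dimethyl-3,7-dioxo-6-vinyloctanoate
Conditions: HCl (cat.), MeOH, 40 °C
Reagents that add atoms: none
Why: Acid-catalysed acetal exchange with methanol removes the methoxymethyl group as dimethoxymethane under conditions that the β-keto ester, the vinyl group and both stereocentres should tolerate.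

Step 9
Reactants: 15 methyl (5R,6S)-8-hydroxy-5,6-dimethyl-3,7-dioxo-6-vinyloctanoate
Product: 18 (4S,5R)-4,5-dimethyl-4-vinyl-5,6-dihydro-2-benzofuran-1,7(3H,4H)-dione, via aldol adduct 16 (not isolated), via cyclohexenone ester 17 (not isolated)
Conditions: piperidine (0.2 equiv), AcOH (0.2 equiv), toluene, 4 Å molecular sieves, 80 °C
Reagents that add atoms: none
Why: Piperidinium acetate makes the C15 methylene, the most acidic position of 15, nucleophilic, and this carbon adds to the C14 carbonyl in a 6-(enolexo)-exo-trig aldol closure (counting the ester enol form) to give 16, after which E1cB loss of water, driven by conjugation of the new C14=C15 bond with the C8 ketone and the C16 ester, gives cyclohexenone 17. The closest known reaction is the intramolecular Knoevenagel (aldol) condensation of a 1,5-dicarbonyl compound, the ring-closing half of a Robinson annulation, followed by lactonisation. Because the ring forces the C18 hydroxymethyl group and the C16 ester to be cis on the double bond, the hydroxyl attacks the ester in a 5-exo-trig acyl substitution, methanol leaves and the butenolide closes in the same flask. No stereocentre is formed, and C10 and C11 cannot epimerise because C11 has no hydrogen and C10 is not alpha to a carbonyl group. The selectivity needed is between two six-ring aldol modes, C15 onto C14 or C18 onto C8, and the far higher acidity of the doubly activated C15 methylene should decide it under this buffered catalysis. The same mildness should avoid retro-Michael rupture of the crowded C10–C11 bond, which a strong base could trigger.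

Step 10
Reactants: 18 (4S,5R)-4,5-dimethyl-4-vinyl-5,6-dihydro-2-benzofuran-1,7(3H,4H)-dione
Product: 19 (4S,5R,7R)-7-hydroxy-4,5-dimethyl-4-vinyl-4,5,6,7-tetrahydro-2-benzofuran-1(3H)-one
Conditions: (3aS)-1-methyl-3,3-diphenyltetrahydro-1H,3H-pyrrolo[1,2-c][1,3,2]oxazaborole [(S)-Me-CBS] (0.3 equiv), catecholborane, toluene, −78 °C
Reagents that add atoms: none
Why: Corey–Bakshi–Shibata reduction, in which the oxazaborolidine binds the C8 ketone with the fully substituted alkenyl carbon C15 as the large group and delivers hydride in a 1,2-sense, should give the 8R alcohol by reagent control, while catecholborane at −78 °C leaves the vinyl group and the lactone alone.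

Step 11
Reactants: 20 but-2-yn-1-ol
Product: 22 (2Z)-3-iodobut-2-en-1-ol, via alkenylalanate 21 (not isolated)
Conditions: NaAlH2(OCH2CH2OMe)2, THF, 0 °C to rt; then I2, −78 °C
Reagents that add atoms: iodine, II
Why: trans-Hydroalumination of the propargylic alkoxide places aluminium on C3 in a five-membered alanate, and iodinolysis with retention gives the vinyl iodide with iodine cis to the carbinol carbon, which fixes the Z geometry of the later C1′=C2′ bond.

Step 12
Reactants: 22 (2Z)-3-iodobut-2-en-1-ol
Product: 23 (2Z)-3-iodobut-2-enal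
Conditions: MnO2, CH2Cl2, rt
Reagents that add atoms: none
Why: Allylic oxidation with MnO2 is neutral and heterogeneous and should give the enal without Z to E isomerisation.

Step 13
Reactants: 23 (2Z)-3-iodobut-2-enal; 24 2-methylallylmagnesium chloride
Product: 26 (4S,5Z)-6-iodo-2-methylhepta-1,5-dien-4-ol, via allylborane 25 (not isolated)
Conditions: (−)-B-methoxydiisopinocampheylborane, 24, Et2O, −78 °C to rt; then 23, −78 °C; NaOH, H2O2
Reagents that add atoms: none
Why: Brown asymmetric allylboration with the methallyl reagent made from (+)-α-pinene adds through a chair-like six-membered transition state to the Si face of the aldehyde, which sets C3′ as S.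

Step 14
Reactants: 26 (4S,5Z)-6-iodo-2-methylhepta-1,5-dien-4-ol
Product: 27 tert-butyl (4S,5Z)-6-iodo-2-methylhepta-1,5-dien-4-yl carbonate
Conditions: Boc2O, 4-(dimethylamino)pyridine (cat.), MeCN, rt
Reagents that add atoms: di-tert-butyl dicarbonate, CC(C)(C)OC(=O)OC(=O)OC(C)(C)C
Why: Nucleophile-catalysed acylation of the secondary alcohol gives the tert-butyl carbonate that serves as the internal oxygen nucleophile of the next step.

Step 15
Reactants: 27 tert-butyl (4S,5Z)-6-iodo-2-methylhepta-1,5-dien-4-yl carbonate
Product: 28 (4R,6S)-4-(iodomethyl)-6-[(1Z)-2-iodoprop-1-en-1-yl]-4-methyl-1,3-dioxan-2-one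
Conditions: IBr, toluene, −85 °C
Reagents that add atoms: iodine monobromide, IBr
Why: Bartlett–Smith iodocarbonate cyclisation, in which the carbonate carbonyl oxygen opens the iodonium ion of the 1,1-disubstituted alkene at its tertiary carbon through a chair-like 6-exo transition state with the alkenyl group and the iodomethyl terminus equatorial, should set C5′ syn to C3′ and expel the tert-butyl group, while the electron-poor vinyl iodide stays inert.

Step 16
Reactants: 28 (4R,6S)-4-(iodomethyl)-6-[(1Z)-2-iodoprop-1-en-1-yl]-4-methyl-1,3-dioxan-2-one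
Product: 29 (2S,3Z)-4-iodo-1-[(2R)-2-methyloxiran-2-yl]pent-3-en-2-ol
Conditions: K2CO3, MeOH, 0 °C to rt
Reagents that add atoms: none
Why: Methanolysis of the cyclic carbonate frees the tertiary alkoxide, which displaces the neighbouring primary iodide (intramolecular Williamson reaction) and gives the epoxide with C5′ unchanged (R).

Step 17
Reactants: 29 (2S,3Z)-4-iodo-1-[(2R)-2-methyloxiran-2-yl]pent-3-en-2-ol
Product: 30 tert-butyl{[(2S,3Z)-4-iodo-1-[(2R)-2-methyloxiran-2-yl]pent-3-en-2-yl]oxy}dimethylsilane
Conditions: tert-butyldimethylsilyl chloride, imidazole, DMF, rt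
Reagents that add atoms: tert-butyldimethylsilyl chloride, CC(C)(C)[Si](C)(C)Cl
Why: Imidazole-promoted silylation masks the C3′ hydroxyl so that it cannot open the neighbouring epoxide under the later acid conditions.

Step 18
Reactants: 19 (4S,5R,7R)-7-hydroxy-4,5-dimethyl-4-vinyl-4,5,6,7-tetrahydro-2-benzofuran-1(3H)-one; 30 tert-butyl{[(2S,3Z)-4-iodo-1-[(2R)-2-methyloxiran-2-yl]pent-3-en-2-yl]oxy}dimethylsilane
Product: 32 (4S,5R,7R)-4-{(3Z,5S)-5-[(tert-butyldimethylsilyl)oxy]-3-methyl-6-[(2R)-2-methyloxiran-2-yl]hex-3-en-1-yl}-7-hydroxy-4,5-dimethyl-4,5,6,7-tetrahydro-2-benzofuran-1(3H)-one, via alkylborane 31 (not isolated)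
Conditions: 9-borabicyclo[3.3.1]nonane, THF, rt; then 30, PdCl2(dppf) [dppf = 1,1′-bis(diphenylphosphino)ferrocene], AsPh3, Cs2CO3, DMF/H2O, rt
Reagents that add atoms: none
Why: B-alkyl Suzuki–Miyaura coupling, in which the borane adds to the open end of the C11 vinyl group to put boron on C13 and the alkylborate transmetallates to the alkenylpalladium iodide formed from 30, should form the C13–C1′ bond with retention of the Z geometry while the lactone, the epoxide and the free C8 hydroxyl survive the mild base.

Step 19
Reactants: 32 (4S,5R,7R)-4-{(3Z,5S)-5-[(tert-butyldimethylsilyl)oxy]-3-methyl-6-[(2R)-2-methyloxiran-2-yl]hex-3-en-1-yl}-7-hydroxy-4,5-dimethyl-4,5,6,7-tetrahydro-2-benzofuran-1(3H)-one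
Product: 33 3′-O-(tert-butyldimethylsilyl) derivative of the target
Conditions: camphor-10-sulfonic acid (0.2 equiv), CH2Cl2 (1 mM), 0 °C to rt
Reagents that add atoms: none
Why: Acid-catalysed intramolecular epoxide opening (hydroxy-epoxide etherification), in which the C8 hydroxyl, held on the same ring face as the C11 arm, attacks the protonated epoxide at its tertiary carbon C5′ with inversion, should turn the (R)-epoxide into the (S)-ether and free the C6′ alcohol, with high dilution against oligomers and the silyl ether keeping the C3′ oxygen out.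

Step 20
Reactants: 33 3′-O-(tert-butyldimethylsilyl) derivative of the target
Product: 34 target
Conditions: HF·pyridine, pyridine, THF, 0 °C to rt
Reagents that add atoms: none
Why: Fluoride-mediated desilylation under buffered conditions should cleave the allylic silyl ether without opening the butenolide or ionising the tertiary ether.

Compound list
1 | methyl hydrogen (R)-3-methylglutarate | COC(=O)C[C@H](C)CC(=O)O | starting material
2 | methyl (3R)-5-hydroxy-3-methylpentanoate | COC(=O)C[C@H](C)CCO | intermediate (not isolated)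
3 | (4R)-4-methyltetrahydro-2H-pyran-2-one | C[C@@H]1CCOC(=O)C1 | intermediate
4 | (3S,4R)-3,4-dimethyltetrahydro-2H-pyran-2-one (trans) | C[C@H]1[C@H](C)CCOC1=O | intermediate
5 | phenyl vinyl sulfoxide | C=CS(=O)c1ccccc1 | starting material
6 | (3S,4R)-3,4-dimethyl-3-[2-(phenylsulfinyl)ethyl]tetrahydro-2H-pyran-2-one (both configurations at sulfur) | O=S(c1ccccc1)CC[C@@]2(C)[C@H](C)CCOC2=O | intermediate
7 | (3S,4R)-3,4-dimethyl-3-vinyltetrahydro-2H-pyran-2-one | C=C[C@@]1(C)[C@H](C)CCOC1=O | intermediate
8 | tributyl[(methoxymethoxy)methyl]stannane | CCCC[Sn](CCCC)(CCCC)COCOC | starting material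
9 | (methoxymethoxy)methyllithium | [Li]COCOC | intermediate (not isolated)
10 | (3S,4R)-6-hydroxy-1-(methoxymethoxy)-3,4-dimethyl-3-vinylhexan-2-one | COCOCC(=O)[C@@](C)(C=C)[C@H](C)CCO | intermediate
11 | (3R,4S)-6-(methoxymethoxy)-3,4-dimethyl-5-oxo-4-vinylhexanoic acid | COCOCC(=O)[C@@](C)(C=C)[C@H](C)CC(=O)O | intermediate
12 | potassium methyl malonate | COC(=O)CC(=O)[O-].[K+] | starting material
13 | acyl imidazolide of 11 | COCOCC(=O)[C@@](C)(C=C)[C@H](C)CC(=O)n1ccnc1 | intermediate (not isolated)
14 | methyl (5R,6S)-8-(methoxymethoxy)-5,6-dimethyl-3,7-dioxo-6-vinyloctanoate | COCOCC(=O)[C@@](C)(C=C)[C@H](C)CC(=O)CC(=O)OC | intermediate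
15 | methyl (5R,6S)-8-hydroxy-5,6-dimethyl-3,7-dioxo-6-vinyloctanoate | COC(=O)CC(=O)C[C@@H](C)[C@](C)(C=C)C(=O)CO | intermediate
16 | methyl (3S,4R)-2-hydroxy-2-(hydroxymethyl)-3,4-dimethyl-6-oxo-3-vinylcyclohexane-1-carboxylate (C1 and C2 unassigned) | COC(=O)C1C(=O)C[C@@H](C)[C@](C)(C=C)C1(O)CO | intermediate (not isolated)
17 | methyl (3S,4R)-2-(hydroxymethyl)-3,4-dimethyl-6-oxo-3-vinylcyclohex-1-ene-1-carboxylate | O=C1C[C@@H](C)[C@](C)(C=C)C(CO)=C1C(=O)OC | intermediate (not isolated)
18 | (4S,5R)-4,5-dimethyl-4-vinyl-5,6-dihydro-2-benzofuran-1,7(3H,4H)-dione | O=C1C[C@@H](C)[C@](C)(C=C)C2=C1C(=O)OC2 | intermediate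
19 | (4S,5R,7R)-7-hydroxy-4,5-dimethyl-4-vinyl-4,5,6,7-tetrahydro-2-benzofuran-1(3H)-one | O[C@@H]1C[C@@H](C)[C@](C)(C=C)C2=C1C(=O)OC2 | intermediate
20 | but-2-yn-1-ol | CC#CCO | starting material
21 | sodium alkenylalanate with a five-membered C3–Al–O ring | CC1=CCO[Al-]1(OCCOC)OCCOC.[Na+] | intermediate (not isolated)
22 | (2Z)-3-iodobut-2-en-1-ol | C/C(I)=C/CO | intermediate
23 | (2Z)-3-iodobut-2-enal | C/C(I)=C/C=O | intermediate
24 | 2-methylallylmagnesium chloride | CC(=C)C[Mg]Cl | starting material
25 | (−)-B-(2-methylallyl)diisopinocampheylborane | C=C(C)CB([C@@H]1C[C@@H]2C[C@H]([C@H]1C)C2(C)C)[C@@H]3C[C@@H]4C[C@H]([C@H]3C)C4(C)C | intermediate (not isolated)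
26 | (4S,5Z)-6-iodo-2-methylhepta-1,5-dien-4-ol | C/C(I)=C/[C@@H](O)CC(C)=C | intermediate
27 | tert-butyl (4S,5Z)-6-iodo-2-methylhepta-1,5-dien-4-yl carbonate | C/C(I)=C/[C@@H](OC(=O)OC(C)(C)C)CC(C)=C | intermediate
28 | (4R,6S)-4-(iodomethyl)-6-[(1Z)-2-iodoprop-1-en-1-yl]-4-methyl-1,3-dioxan-2-one | C/C(I)=C/[C@@H]1C[C@](C)(CI)OC(=O)O1 | intermediate
29 | (2S,3Z)-4-iodo-1-[(2R)-2-methyloxiran-2-yl]pent-3-en-2-ol | C/C(I)=C/[C@@H](O)C[C@]1(C)CO1 | intermediate
30 | tert-butyl{[(2S,3Z)-4-iodo-1-[(2R)-2-methyloxiran-2-yl]pent-3-en-2-yl]oxy}dimethylsilane | C/C(I)=C/[C@@H](O[Si](C)(C)C(C)(C)C)C[C@]1(C)CO1 | intermediate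
31 | (4S,5R,7R)-4-[2-(9-borabicyclo[3.3.1]nonan-9-yl)ethyl]-7-hydroxy-4,5-dimethyl-4,5,6,7-tetrahydro-2-benzofuran-1(3H)-one | O[C@@H]1C[C@@H](C)[C@](C)(CCB3C4CCCC3CCC4)C2=C1C(=O)OC2 | intermediate (not isolated)
32 | (4S,5R,7R)-4-{(3Z,5S)-5-[(tert-butyldimethylsilyl)oxy]-3-methyl-6-[(2R)-2-methyloxiran-2-yl]hex-3-en-1-yl}-7-hydroxy-4,5-dimethyl-4,5,6,7-tetrahydro-2-benzofuran-1(3H)-one | O[C@@H]1C[C@@H](C)[C@](C)(CC/C(C)=C\[C@@H](O[Si](C)(C)C(C)(C)C)C[C@]3(C)CO3)C2=C1C(=O)OC2 | intermediate
33 | 3′-O-(tert-butyldimethylsilyl) derivative of the target | C/C1=C/[C@@H](O[Si](C)(C)C(C)(C)C)C[C@@](C)(CO)O[C@@H]2C[C@@H](C)[C@](C)(CC1)C1=C2C(=O)OC1 | intermediate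
34 | target | C/C1=C/[C@@H](O)C[C@@](C)(CO)O[C@@H]2C[C@@H](C)[C@](C)(CC1)C1=C2C(=O)OC1 | target

Total step count: 20.
Longest linear sequence: 13 steps (steps 1–10 and 18–20, from 1 to 34); the bridge fragment 30 takes 7 steps (11–17).

Steps most likely to fail

Step 19. Capture of the acid-activated tertiary epoxide by the distant C8 hydroxyl through a twelve-membered transition state may be slower than hydride shift to an aldehyde, proton loss to an allylic alcohol or intermolecular opening. The fallback reverses the order of the two bridge-forming bonds and sets out from 19 and 30, before any coupling. BF3·OEt2 (cat.) in CH2Cl2 at −78 to −40 °C, with 19 in excess and recovered, should open the epoxide of 30 at C5′ with inversion to give the vinyl iodide ether F1. 9-Borabicyclo[3.3.1]nonane then hydroborates the C11 vinyl group to the alkylborane F2, and PdCl2(dppf), AsPh3 and Cs2CO3 in DMF/THF/H2O at high dilution close the ring by an intramolecular B-alkyl Suzuki–Miyaura coupling, which comes back to the route at 33.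

Step 9. Addition to the hindered C14 carbonyl may be slow under amine catalysis, so that enolisation toward C18 with aldol closure onto C8, or retro-Michael fragmentation, takes over. The fallback sets out from the protected compound 14. TiCl4 and pyridine in THF at 0 °C to rt (titanium-enolate Knoevenagel condensation) should close the six-membered ring to the cyclohexenone ester F3 while the C18 oxygen is still masked, so that only C15 can act as the nucleophile. HCl in MeOH then removes the methoxymethyl group and the freed hydroxyl lactonises, which comes back to the route at 18.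

Step 3. Conjugate addition of the hindered enolate to the weak acceptor may be sluggish, with proton transfer and oligomerisation of the sulfoxide competing and facial selectivity eroding at higher temperature. The fallback sets out from 4. The same lithium enolate is added to acetaldehyde at −78 °C (aldol addition, same facial bias) to give the hydroxyethyl lactone F4. Dehydration of the secondary alcohol with Ph2S[OC(CF3)2Ph]2 (Martin sulfurane) in CH2Cl2, which can take a hydrogen only from the methyl group, should give the vinyl lactone and comes back to the route at 7.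

Further compounds
F1 | step 19 | (4S,5R,7R)-7-{[(2S,4S,5Z)-4-[(tert-butyldimethylsilyl)oxy]-1-hydroxy-6-iodo-2-methylhept-5-en-2-yl]oxy}-4,5-dimethyl-4-vinyl-4,5,6,7-tetrahydro-2-benzofuran-1(3H)-one | C/C(I)=C/[C@@H](O[Si](C)(C)C(C)(C)C)C[C@@](C)(CO)O[C@@H]1C[C@@H](C)[C@](C)(C=C)C2=C1C(=O)OC2
F2 | step 19 | 9-borabicyclo[3.3.1]nonane adduct of F1 at C13 | C/C(I)=C/[C@@H](O[Si](C)(C)C(C)(C)C)C[C@@](C)(CO)O[C@@H]1C[C@@H](C)[C@](C)(CCB3C4CCCC3CCC4)C2=C1C(=O)OC2
F3 | step 9 | methyl (3S,4R)-2-[(methoxymethoxy)methyl]-3,4-dimethyl-6-oxo-3-vinylcyclohex-1-ene-1-carboxylate | O=C1C[C@@H](C)[C@](C)(C=C)C(COCOC)=C1C(=O)OC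
F4 | step 3 | (3R,4R)-3-(1-hydroxyethyl)-3,4-dimethyltetrahydro-2H-pyran-2-one (carbinol centre unassigned) | CC(O)[C@@]1(C)[C@H](C)CCOC1=O
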